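**Plan**

- Retrosynthesis: the acid comes from its methyl ester. The C2–C3 bond is cut back to a 3-siloxy-1,2-dioxane (cyclic peroxycarbenium ion plus silyl ketene acetal). The 1,2-dioxane is then cut across at C5–C6 and O2–C3 into two three-atom pieces: C6–O1–O2 as the silyl peroxyketal of a dienone (15 of the 22 carbons), and C3–C4–C5 as a 2-ethyl-siloxycyclopropane.
- Enabling feature: in the 1,2-dioxane ring, C6 is a ketone-level carbon that already carries the peroxide, so it is a latent peroxycarbenium ion. C5 is β to the aldehyde-level carbon C3, so C3–C4–C5 can be delivered as an aldehyde homoenolate (cyclopropanol ether). This joins two acceptor carbons (C5 and C6) by polarity reversal and lets peroxide oxygen O2 trap the oxocarbenium ion at C3.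
- Forward: (E)-pent-2-enal → allylic alcohol → Johnson–Claisen ester → alkyne → carbocupration/acylation → dienone → silyl peroxyketal (fragment A). (R)-1,2-Epoxybutane → cyclopropane ester → cyclopropyl acetate → siloxycyclopropane (fragment B). A (3+3) annulation of A and B forms the only ring, then the acetate chain is put on C3 and the ester is saponified.
- Stereochemistry: C10 from catalytic asymmetric ethylation and 1,3-chirality transfer in the Claisen step. Both E-alkenes from the Claisen chair and from syn-carbocupration. C4 from (R)-1,2-epoxybutane (inversion on cyclopropanation). C6 in the annulation (substrate control by C4, epimer separable). C3 by axial attack on the cyclic peroxycarbenium ion.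

Key step: step 13

Remark: 9 and 10 (ketal carbon) and 20 (C3) are carried as mixtures at centres that the next cation-forming step planarises. The C6 epimer expected beside 20 is removed by chromatography at the stage of 22.

**Step 1**
Reactants: 1 (E)-pent-2-enal
Product: 2 (3R,4E)-hept-4-en-3-ol
Conditions: Et2Zn (1.5 eq), (+)-DAIB (5 mol%), toluene, 0 °C; aq. NH4Cl
Reagents that add atoms: diethylzinc, CC[Zn]CC
Why: Amino-alcohol-catalysed enantioselective 1,2-addition of a dialkylzinc to an enal; the (−)-ligand is known to give (S)-carbinols with this substituent pattern, so the (+)-ligand should deliver ethyl to the face that gives the (R)-carbinol.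

**Step 2**
Reactants: 2 (3R,4E)-hept-4-en-3-ol
Product: 3 ethyl (3R,4E)-3-ethylhept-4-enoate
Conditions: MeC(OEt)3 (6 eq), EtCO2H (5 mol%), 140 °C, EtOH distilled off
Reagents that add atoms: triethyl orthoacetate, CC(OCC)(OCC)OCC
Why: Johnson–Claisen rearrangement through a chair transition state with the carbinol ethyl group equatorial, which should give the E-alkene and transfer the carbinol configuration suprafacially to the new C–C bond, setting the (R)-centre that becomes C10.

**Step 3**
Reactants: 3 ethyl (3R,4E)-3-ethylhept-4-enoate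
Product: 4 (3R,4E)-3-ethylhept-4-enal
Conditions: iBu2AlH (1.05 eq), CH2Cl2, −78 °C; aq. KNaC4H4O6
Reagents that add atoms: none
Why: Partial reduction of an ester with iBu2AlH at low temperature stops at the aluminium hemiacetal, which gives the aldehyde on work-up; the stereocentre is β to the carbonyl and cannot epimerise.

**Step 4**
Reactants: 4 (3R,4E)-3-ethylhept-4-enal
Product: 5 (4R,5E)-4-ethyloct-5-en-1-yne
Conditions: dimethyl (1-diazo-2-oxopropyl)phosphonate, K2CO3, MeOH, 0 °C → rt
Reagents that add atoms: dimethyl (1-diazo-2-oxopropyl)phosphonate, COP(=O)(OC)C(=[N+]=[N-])C(C)=O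
Why: Ohira–Bestmann homologation turns the aldehyde into the terminal alkyne under mildly basic conditions that leave the β-stereocentre and the E-alkene untouched.

**Step 5**
Reactants: 5 (4R,5E)-4-ethyloct-5-en-1-yne
Product: 7 (4E,7R,8E)-5,7-diethylundeca-4,8-dien-3-one, via alkenylcopper 6 (not isolated)
Conditions: EtMgBr, CuBr·SMe2, Et2O/Me2S, −45 °C; add 5, −25 °C; then EtCOCl, Pd(PPh3)4 (3 mol%), THF, −25 → 0 °C
Reagents that add atoms: ethylmagnesium bromide, CC[Mg]Br; propionyl chloride, CCC(Cl)=O
Why: Normant carbocupration adds ethyl and copper syn across the terminal alkyne with copper on the terminal carbon, and Pd-catalysed acylation of 6 with retention should place the propionyl group cis to the new ethyl group, which is the (4E)-enone; the isolated 1,2-disubstituted alkene does not carbometalate.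

**Step 6**
Reactants: 7 (4E,7R,8E)-5,7-diethylundeca-4,8-dien-3-one
Product: 8 (4E,7R,8E)-5,7-diethyl-3,3-dimethoxyundeca-4,8-diene
Conditions: MeOSiMe3 (2.5 eq), Me3SiOTf (5 mol%), CH2Cl2, −78 °C; pyridine quench
Reagents that add atoms: methoxytrimethylsilane, CO[Si](C)(C)C
Why: Noyori ketalisation (alkoxysilane with catalytic silyl triflate at low temperature) is the mild aprotic way to ketalise an enone without moving or isomerising its double bonds.

**Step 7**
Reactants: 8 (4E,7R,8E)-5,7-diethyl-3,3-dimethoxyundeca-4,8-diene
Product: 9 (4E,7R,8E)-5,7-diethyl-3-hydroperoxy-3-methoxyundeca-4,8-diene (both C3 epimers)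
Conditions: H2O2 (anhydrous in Et2O, 5 eq), pyridinium p-toluenesulfonate (5 mol%), Et2O, −20 °C, short reaction time
Reagents that add atoms: hydrogen peroxide, OO
Why: Acid-catalysed exchange of one methoxy group of a ketal for hydrogen peroxide (perketalisation) through the allyl-stabilised oxocarbenium ion, run cold and short so that the kinetic product of attack at the ketal carbon is collected; the new centre is of no consequence.

**Step 8**
Reactants: 9 (4E,7R,8E)-5,7-diethyl-3-hydroperoxy-3-methoxyundeca-4,8-diene
Product: 10 triethyl{[(4E,7R,8E)-5,7-diethyl-3-methoxyundeca-4,8-dien-3-yl]peroxy}silane (both C3 epimers)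
Conditions: Et3SiCl, imidazole, DMF, 0 °C
Reagents that add atoms: chlorotriethylsilane, CC[Si](Cl)(CC)CC
Why: Silylation of a hydroperoxide with a silyl chloride and imidazole is standard and non-acidic, so the acid-labile peroxyketal should survive.

**Step 9**
Reactants: 11 (R)-1,2-epoxybutane
Product: 12 ethyl (1S,2S)-2-ethylcyclopropane-1-carboxylate
Conditions: (EtO)2P(O)CH2CO2Et, NaH, toluene, 110 °C, sealed vessel
Reagents that add atoms: triethyl phosphonoacetate, CCOC(=O)CP(=O)(OCC)OCC
Why: Wadsworth–Emmons cyclopropanation of a terminal epoxide, in which the phosphonoacetate anion opens the epoxide at CH2, the phosphoryl group migrates to the alkoxide and the ester enolate closes by 3-exo-tet displacement with inversion at the ethyl-bearing carbon, which should give the trans (1S,2S) ester from the (R)-epoxide.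

**Step 10**
Reactants: 12 ethyl (1S,2S)-2-ethylcyclopropane-1-carboxylate
Product: 14 1-[(1S,2S)-2-ethylcyclopropyl]ethan-1-one, via Weinreb amide 13 (not isolated)
Conditions: MeNH(OMe)·HCl (1.5 eq), MeMgCl (5 eq), THF, −20 → 0 °C
Reagents that add atoms: methylmagnesium chloride, C[Mg]Cl
Why: One-pot conversion of an ester into a methyl ketone by way of the Weinreb amide 13, whose chelated tetrahedral adduct prevents a second addition; the ethyl-bearing ring carbon is not touched.

**Step 11**
Reactants: 14 1-[(1S,2S)-2-ethylcyclopropyl]ethan-1-one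
Product: 15 (1S,2S)-2-ethylcyclopropyl acetate
Conditions: (CF3CO)2O, urea·H2O2, Na2HPO4, CH2Cl2, 0 °C → rt
Reagents that add atoms: trifluoroperacetic acid (made in the flask from trifluoroacetic anhydride and urea–hydrogen peroxide), OOC(=O)C(F)(F)F
Why: Baeyer–Villiger oxidation in which the cyclopropyl group migrates in preference to methyl and with retention, the established way from cyclopropyl methyl ketones to cyclopropyl acetates.

**Step 12**
Reactants: 15 (1S,2S)-2-ethylcyclopropyl acetate
Product: 17 triethyl{[(1S,2S)-2-ethylcyclopropyl]oxy}silane, via cyclopropanol 16 (not isolated)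
Conditions: MeLi (2.1 eq), Et2O, −78 °C; cold aq. NH4Cl; then Et3SiCl, imidazole, CH2Cl2, 0 °C
Reagents that add atoms: chlorotriethylsilane, CC[Si](Cl)(CC)CC
Why: Cleavage of the acetate with methyllithium avoids the protic base that would open the cyclopropanol to an aldehyde, and silylation of crude 16 gives the homoenol silyl ether; the ethyl-bearing centre is untouched.

**Step 13**
Reactants: 10 triethyl{[(4E,7R,8E)-5,7-diethyl-3-methoxyundeca-4,8-dien-3-yl]peroxy}silane; 17 triethyl{[(1S,2S)-2-ethylcyclopropyl]oxy}silane
Product: 20 triethyl{[(4S,6R)-4,6-diethyl-6-[(1E,4R,5E)-2,4-diethylocta-1,5-dien-1-yl]-1,2-dioxan-3-yl]oxy}silane (both C3 anomers), via peroxycarbenium triflate 18 (not isolated), via silyloxocarbenium triflate 19 (not isolated)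
Conditions: 17 (2 eq), Et3SiOTf (15 mol%), 2,6-di-tert-butyl-4-methylpyridine (20 mol%), CH2Cl2, −78 → −40 °C
Reagents that add atoms: none
Why: Proposed new method: the silyl triflate ionises the methoxy group of 10 to the allyl-conjugated peroxycarbenium ion 18, the unsubstituted CH2 carbon of the siloxycyclopropane 17 (an aldehyde homoenolate equivalent, so that the two acceptor-type carbons C5 and C6 are joined by polarity reversal) attacks C6 while the C1–C3 bond of the three-membered ring opens to the silyloxocarbenium ion 19, and the silylperoxy oxygen closes on C3 with loss of Et3Si+, which carries the chain. The closest known reactions are the annulation of silyl peroxyketal-derived peroxycarbenium ions with alkenes to 1,2-dioxolanes, the Lewis-acid addition of silyl enol ethers and allylsilanes to peroxycarbenium ions, the electrophilic opening of siloxycyclopropanes at the CH2 carbon, and the (3+3) annulation of donor–acceptor cyclopropanes with nitrones. The 1,2-dioxane closes in the 6-exo-trig mode (O2 onto the exocyclic C3=O+ bond of 19). C4 is carried unchanged from 17 because only the C1–C3 bond of the cyclopropane breaks; C6 is set in the C–C bond formation under the control of C4, the compact chair-like array that O2 needs to reach C3 being expected to put the C6 ethyl group equatorial and syn to the C4 ethyl group with the flatter alkenyl group axial, a preference that may be modest so that the 6-epimer is removed after step 14; C3 forms as an anomeric mixture that step 14 erases. The step needs attack at C6 and not at C8 of the allyl cation, which the charge on C6–O and the full substitution of C8 should secure, and ring opening at CH2, which the oxygen donor on C1 and the free CH2 position should secure; the E geometry of C7=C8 keeps the C11=C12 alkene out of reach of C6, and the hindered pyridine removes the acid that would protodesilylate 17.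

**Step 14**
Reactants: 20 triethyl{[(4S,6R)-4,6-diethyl-6-[(1E,4R,5E)-2,4-diethylocta-1,5-dien-1-yl]-1,2-dioxan-3-yl]oxy}silane
Product: 22 methyl 2-[(3S,4S,6R)-4,6-diethyl-6-[(1E,4R,5E)-2,4-diethylocta-1,5-dien-1-yl]-1,2-dioxan-3-yl]acetate, via cyclic peroxycarbenium triflate 21 (not isolated)
Conditions: CH2=C(OMe)OSiMe2tBu (3 eq), Me3SiOTf (20 mol%), CH2Cl2, −78 °C
Reagents that add atoms: tert-butyl[(1-methoxyethenyl)oxy]dimethylsilane, C=C(OC)O[Si](C)(C)C(C)(C)C
Why: Mukaiyama-type substitution of a 3-oxygenated 1,2-dioxane through its cyclic peroxycarbenium ion 21, a known way to 1,2-dioxan-3-yl acetates, in which the silyl ketene acetal should attack C3 axially on the half-chair that has both ring ethyl groups pseudo-equatorial (the other half-chair has them syn-diaxial), placing the acetate chain cis to the C4 ethyl group, which is (3S).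

**Step 15**
Reactants: 22 methyl 2-[(3S,4S,6R)-4,6-diethyl-6-[(1E,4R,5E)-2,4-diethylocta-1,5-dien-1-yl]-1,2-dioxan-3-yl]acetate
Product: 23 plakortide N, 2-[(3S,4S,6R)-4,6-diethyl-6-[(1E,4R,5E)-2,4-diethylocta-1,5-dien-1-yl]-1,2-dioxan-3-yl]acetic acid
Conditions: LiOH (5 eq), THF/MeOH/H2O, 0 °C; then aq. HCl to pH 3
Reagents that add atoms: lithium hydroxide, [Li+].[OH-]
Why: Saponification of the methyl ester with LiOH at 0 °C, conditions that dialkyl peroxides of this type tolerate, followed by mild acidification; no stereocentre is touched.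

**Compound list**

1 | (E)-pent-2-enal | CC/C=C/C=O | starting material
2 | (3R,4E)-hept-4-en-3-ol | CC[C@@H](O)/C=C/CC | intermediate
3 | ethyl (3R,4E)-3-ethylhept-4-enoate | CC/C=C/[C@H](CC)CC(=O)OCC | intermediate
4 | (3R,4E)-3-ethylhept-4-enal | CC/C=C/[C@H](CC)CC=O | intermediate
5 | (4R,5E)-4-ethyloct-5-en-1-yne | CC/C=C/[C@H](CC)CC#C | intermediate
6 | [(1E,4R,5E)-2,4-diethylocta-1,5-dien-1-yl]copper (MgBr2 complex, copper cis to the new ethyl group) | CC/C=C/[C@H](CC)C/C(=C/[Cu])CC | intermediate
7 | (4E,7R,8E)-5,7-diethylundeca-4,8-dien-3-one | CC/C=C/[C@H](CC)C/C(=C/C(=O)CC)CC | intermediate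
8 | (4E,7R,8E)-5,7-diethyl-3,3-dimethoxyundeca-4,8-diene | CC/C=C/[C@H](CC)C/C(=C/C(OC)(OC)CC)CC | intermediate
9 | (4E,7R,8E)-5,7-diethyl-3-hydroperoxy-3-methoxyundeca-4,8-diene (C3 epimers) | CC/C=C/[C@H](CC)C/C(=C/C(OC)(OO)CC)CC | intermediate
10 | triethyl{[(4E,7R,8E)-5,7-diethyl-3-methoxyundeca-4,8-dien-3-yl]peroxy}silane (C3 epimers) | CC/C=C/[C@H](CC)C/C(=C/C(OC)(OO[Si](CC)(CC)CC)CC)CC | intermediate
11 | (R)-1,2-epoxybutane | CC[C@@H]1CO1 | starting material
12 | ethyl (1S,2S)-2-ethylcyclopropane-1-carboxylate | C1[C@H](CC)[C@H]1C(=O)OCC | intermediate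
13 | (1S,2S)-2-ethyl-N-methoxy-N-methylcyclopropane-1-carboxamide | C1[C@H](CC)[C@H]1C(=O)N(C)OC | intermediate
14 | 1-[(1S,2S)-2-ethylcyclopropyl]ethan-1-one | C1[C@H](CC)[C@H]1C(C)=O | intermediate
15 | (1S,2S)-2-ethylcyclopropyl acetate | C1[C@H](CC)[C@H]1OC(C)=O | intermediate
16 | (1S,2S)-2-ethylcyclopropan-1-ol | C1[C@H](CC)[C@H]1O | intermediate
17 | triethyl{[(1S,2S)-2-ethylcyclopropyl]oxy}silane | C1[C@H](CC)[C@H]1O[Si](CC)(CC)CC | intermediate
18 | peroxycarbenium triflate from 10 (O-silylperoxy oxocarbenium ion at C6) | CC/C=C/[C@H](CC)C/C(=C/C(CC)=[O+]O[Si](CC)(CC)CC)CC.[O-]S(=O)(=O)C(F)(F)F | intermediate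
19 | ring-opened silyloxocarbenium triflate (C5–C6 bond formed, C3=O+ open) | CC/C=C/[C@H](CC)C/C(=C/[C@@](OO[Si](CC)(CC)CC)(CC)C[C@H](CC)C=[O+][Si](CC)(CC)CC)CC.[O-]S(=O)(=O)C(F)(F)F | intermediate
20 | triethyl{[(4S,6R)-4,6-diethyl-6-[(1E,4R,5E)-2,4-diethylocta-1,5-dien-1-yl]-1,2-dioxan-3-yl]oxy}silane (C3 anomers) | CC/C=C/[C@H](CC)C/C(=C/[C@@]1(CC)C[C@H](CC)C(O[Si](CC)(CC)CC)OO1)CC | intermediate
21 | cyclic peroxycarbenium triflate from 20 (O2=C3 cation of the 1,2-dioxane) | CC/C=C/[C@H](CC)C/C(=C/[C@@]1(CC)C[C@H](CC)C=[O+]O1)CC.[O-]S(=O)(=O)C(F)(F)F | intermediate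
22 | methyl 2-[(3S,4S,6R)-4,6-diethyl-6-[(1E,4R,5E)-2,4-diethylocta-1,5-dien-1-yl]-1,2-dioxan-3-yl]acetate | CC/C=C/[C@H](CC)C/C(=C/[C@@]1(CC)C[C@H](CC)[C@H](CC(=O)OC)OO1)CC | intermediate
23 | plakortide N, 2-[(3S,4S,6R)-4,6-diethyl-6-[(1E,4R,5E)-2,4-diethylocta-1,5-dien-1-yl]-1,2-dioxan-3-yl]acetic acid | CC/C=C/[C@H](CC)C/C(=C/[C@@]1(CC)C[C@H](CC)[C@H](CC(=O)O)OO1)CC | target

**Step count**

Total steps: 15. Longest linear sequence: 11 steps (steps 1–8, then 13–15).

**Steps most likely to fail**

1. Step 13. The opening of the cyclopropane may be slower than the decay of the peroxycarbenium ion: 1,2-shift of the alkenyl group to oxygen, capture at the remote allyl terminus, or loss of the C7=C8 geometry. The facial discrimination at C6 may also be low. The fallback uses only known reactions, sets out from 17 and 7, and comes back at 20.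
 - Ring-opening bromination of 17 with N-bromosuccinimide (CH2Cl2, 0 °C) should give (R)-2-(bromomethyl)butanal F1.
 - F1 is protected at once with Me3SiOCH2CH2OSiMe3 and catalytic Me3SiOTf at −78 °C as 2-[(2R)-1-bromobutan-2-yl]-1,3-dioxolane F2.
 - Mg in THF converts F2 into [(2R)-2-(1,3-dioxolan-2-yl)butyl]magnesium bromide F3.
 - F3 adds 1,2 to enone 7 in the presence of CeCl3 at −78 °C to give the tertiary allylic alcohol (4E,7R,8E)-3-[(2S)-2-(1,3-dioxolan-2-yl)butyl]-5,7-diethylundeca-4,8-dien-3-ol F4 as both C3 epimers.
 - Acid-catalysed perhydrolysis of F4 (50% H2O2, cat. H2SO4, THF, 0 °C) exchanges the tertiary hydroxyl for a hydroperoxide and hydrolyses the acetal. The hydroperoxy aldehyde closes to (4S,6R)-4,6-diethyl-6-[(1E,4R,5E)-2,4-diethylocta-1,5-dien-1-yl]-1,2-dioxan-3-ol F5, which is separated from its C6 epimer.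
 - Silylation of F5 with Et3SiCl and imidazole gives 20.
 - This path forms the two ring bonds in separate operations and also gives both C6 epimers.

2. Step 7. The allyl-stabilised oxocarbenium ion from 8 may be captured by hydrogen peroxide at its remote terminus (C5 of the undecadiene). Alternatively 9 may re-ionise and close to a 1,2-dioxolane or lose the alkene geometry. In the fallback the free hydroperoxide stage is left out. Ketal 8 is ionised with catalytic Me3SiOTf at −78 °C in the presence of Et3SiOOSiEt3, whose peroxide oxygen is already capped. Silyl peroxyketal 10 is then formed directly from 8, and neither 9 nor any other new compound is made.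

3. Step 14. The cyclic peroxycarbenium ion may lose the C4 proton (epimerisation at C4 through a cyclic peroxy enol ether). The Lewis acid may ionise the tertiary allylic C6–O1 bond. The attack at C3 may be poorly face-selective.

**Further compounds**

F1 | step 13 | (R)-2-(bromomethyl)butanal | BrC[C@H](CC)C=O
F2 | step 13 | 2-[(2R)-1-bromobutan-2-yl]-1,3-dioxolane | BrC[C@H](CC)C1OCCO1
F3 | step 13 | [(2R)-2-(1,3-dioxolan-2-yl)butyl]magnesium bromide | Br[Mg]C[C@H](CC)C1OCCO1
F4 | step 13 | (4E,7R,8E)-3-[(2S)-2-(1,3-dioxolan-2-yl)butyl]-5,7-diethylundeca-4,8-dien-3-ol (C3 epimers) | CC/C=C/[C@H](CC)C/C(=C/C(O)(CC)C[C@H](CC)C1OCCO1)CC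
F5 | step 13 | (4S,6R)-4,6-diethyl-6-[(1E,4R,5E)-2,4-diethylocta-1,5-dien-1-yl]-1,2-dioxan-3-ol (C3 anomers) | CC/C=C/[C@H](CC)C/C(=C/[C@@]1(CC)C[C@H](CC)C(O)OO1)CC
F0 | step 7 | none | none
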